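**Retrosynthetic overview**
1. Target 18 ⇐ bis-benzyl ether 17 by O-debenzylation (H2/Pd).
2. 17 ⇐ (R)-β-veratryl-γ-butyrolactone 14 + benzylic bromide 15 by trans-selective enolate benzylation; C3 is set by C4.
3. 14 ⇐ γ,δ-unsaturated ester 10 by ozonolysis/NaBH4 and lactonisation. This is the only ring that is made (the butyrolactone); both arenes are bought.
4. 10 ⇐ allylic alcohol 6 + orthoacetate 7 by Johnson–Claisen [3,3] shift, which forms the C4–CH2C(=O) bond with C–O → C–C chirality transfer.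
5. 6 ⇐ (R)-but-3-yn-2-ol 1 + veratryl bromide 2 by acetylide benzylation and trans-reduction.

Assumption: (R)-but-3-yn-2-ol (≥98% ee) and 3,4-bis(benzyloxy)benzyl bromide are bought as catalogue items.

**Step 1**
Reactants: 1 (R)-but-3-yn-2-ol; 2 3,4-dimethoxybenzyl bromide
Product: 4 (R)-5-(3,4-dimethoxyphenyl)pent-3-yn-2-ol, via bis(bromomagnesium) alkoxide acetylide 3 (not isolated)
Conditions: EtMgBr (2.1 equiv), THF, 0 °C → rt; CuCl (10 mol%), then 2, 50 °C; aq. NH4Cl
Reagents that add atoms: none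
Why: Cu(I)-catalysed alkylation of the alkynyl Grignard with a reactive benzylic bromide forms the sp–sp3 bond while the magnesium alkoxide stays inert; the bought carbinol stereocentre is not touched.

**Step 2**
Reactants: 4 (R)-5-(3,4-dimethoxyphenyl)pent-3-yn-2-ol
Product: 6 (2R,3E)-5-(3,4-dimethoxyphenyl)pent-3-en-2-ol, via cyclic vinylalanate 5 (not isolated)
Conditions: Red-Al (2.5 equiv), THF, 0 °C → rt; aq. NaOH
Reagents that add atoms: none
Why: Alkoxide-directed trans-hydroalumination of a propargylic alcohol (Red-Al reduction) followed by protonolysis gives only the E-alkene, and the carbinol centre is unaffected.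

**Step 3**
Reactants: 6 (2R,3E)-5-(3,4-dimethoxyphenyl)pent-3-en-2-ol; 7 triethyl orthoacetate
Product: 10 ethyl (3R,4E)-3-(3,4-dimethoxybenzyl)hex-4-enoate, via mixed orthoester 8 (not isolated), via ketene acetal 9 (not isolated)
Conditions: 7 (6 equiv), EtCO2H (10 mol%), 140 °C, EtOH distilled off
Reagents that add atoms: none
Why: Johnson–Claisen [3,3]-sigmatropic rearrangement through a chair transition state with the carbinol methyl equatorial; the new C–C bond forms suprafacially on the face the C–O bond leaves, so the (R)-carbinol of the E-alkene becomes the (R)-C3 centre and an E-propenyl group.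

**Step 4**
Reactants: 10 ethyl (3R,4E)-3-(3,4-dimethoxybenzyl)hex-4-enoate
Product: 14 (R)-4-(3,4-dimethoxybenzyl)dihydrofuran-2(3H)-one, via secondary ozonide 11 (not isolated), via aldehyde ester 12 (not isolated), via hydroxy ester 13 (not isolated)
Conditions: O3, CH2Cl2, −78 °C (Sudan Red 7B end point); NaBH4, MeOH, −78 → 0 °C; 2 M HCl, rt
Reagents that add atoms: ozone, [O-][O+]=O
Why: Ozonolysis with reductive NaBH4 work-up turns the propenyl group into CH2OH, and the γ-hydroxy ester lactonises on acidification; the α-chiral aldehyde is reduced in situ faster than it can epimerise, so the stereocentre is kept.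

**Step 5**
Reactants: 14 (R)-4-(3,4-dimethoxybenzyl)dihydrofuran-2(3H)-one; 15 3,4-bis(benzyloxy)benzyl bromide
Product: 17 (3R,4R)-3-[3,4-bis(benzyloxy)benzyl]-4-(3,4-dimethoxybenzyl)dihydrofuran-2(3H)-one, via lithium enolate 16 (not isolated)
Conditions: LiHMDS (1.05 equiv), THF, −78 °C; 15 (1.1 equiv), DMPU, −78 → −20 °C
Reagents that add atoms: none
Why: Alkylation of the lactone lithium enolate takes place on the face anti to the β-benzyl group (1,2-induction), giving the trans (3R,4R) lactone, which is also the thermodynamic isomer.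

**Step 6**
Reactants: 17 (3R,4R)-3-[3,4-bis(benzyloxy)benzyl]-4-(3,4-dimethoxybenzyl)dihydrofuran-2(3H)-one
Product: 18 3'-O-demethylarctigenin, (3R,4R)-3-(3,4-dihydroxybenzyl)-4-(3,4-dimethoxybenzyl)dihydrofuran-2(3H)-one
Conditions: H2 (1 atm), 10% Pd/C, EtOAc/EtOH, rt
Reagents that add atoms: none
Why: Catalytic hydrogenolysis cleaves the two aryl benzyl ethers only; lactone, methyl ethers and both stereocentres are inert.

**Compound list**
1 | (R)-but-3-yn-2-ol | C[C@@H](O)C#C | starting material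
2 | 3,4-dimethoxybenzyl bromide (4-(bromomethyl)-1,2-dimethoxybenzene) | COc1ccc(CBr)cc1OC | starting material
3 | bromomagnesium (R)-4-(bromomagnesio)but-3-yn-2-olate | C[C@@H](O[Mg]Br)C#C[Mg]Br | intermediate
4 | (R)-5-(3,4-dimethoxyphenyl)pent-3-yn-2-ol | C[C@@H](O)C#CCc1ccc(OC)c(OC)c1 | intermediate
5 | sodium (5R)-3-(3,4-dimethoxybenzyl)-2,2-bis(2-methoxyethoxy)-5-methyl-2,5-dihydro-1,2-oxaaluminol-2-uide (cyclic vinylalanate) | C[C@@H]1C=C(Cc2ccc(OC)c(OC)c2)[Al-](OCCOC)(OCCOC)O1.[Na+] | intermediate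
6 | (2R,3E)-5-(3,4-dimethoxyphenyl)pent-3-en-2-ol | C[C@@H](O)/C=C/Cc1ccc(OC)c(OC)c1 | intermediate
7 | triethyl orthoacetate | CC(OCC)(OCC)OCC | starting material
8 | 4-[(2E,4R)-4-(1,1-diethoxyethoxy)pent-2-en-1-yl]-1,2-dimethoxybenzene (mixed orthoester) | CCOC(C)(OCC)O[C@H](C)/C=C/Cc1ccc(OC)c(OC)c1 | intermediate
9 | 4-{(2E,4R)-4-[(1-ethoxyethenyl)oxy]pent-2-en-1-yl}-1,2-dimethoxybenzene (ketene acetal) | C=C(OCC)O[C@H](C)/C=C/Cc1ccc(OC)c(OC)c1 | intermediate
10 | ethyl (3R,4E)-3-(3,4-dimethoxybenzyl)hex-4-enoate | CCOC(=O)C[C@@H](Cc1ccc(OC)c(OC)c1)/C=C/C | intermediate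
11 | ethyl (3R)-3-(3,4-dimethoxybenzyl)-3-(5-methyl-1,2,4-trioxolan-3-yl)propanoate (secondary ozonide, isomers at the two trioxolane carbons) | CCOC(=O)C[C@@H](Cc1ccc(OC)c(OC)c1)C1OOC(C)O1 | intermediate
12 | ethyl (3R)-3-(3,4-dimethoxybenzyl)-4-oxobutanoate | CCOC(=O)C[C@@H](Cc1ccc(OC)c(OC)c1)C=O | intermediate
13 | ethyl (3R)-3-(3,4-dimethoxybenzyl)-4-hydroxybutanoate | CCOC(=O)C[C@@H](Cc1ccc(OC)c(OC)c1)CO | intermediate
14 | (R)-4-(3,4-dimethoxybenzyl)dihydrofuran-2(3H)-one | COc1ccc(C[C@H]2COC(=O)C2)cc1OC | intermediate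
15 | 3,4-bis(benzyloxy)benzyl bromide | BrCc1ccc(OCc2ccccc2)c(OCc2ccccc2)c1 | starting material
16 | lithium (4R)-4-(3,4-dimethoxybenzyl)-4,5-dihydrofuran-2-olate | COc1ccc(C[C@H]2COC(O[Li])=C2)cc1OC | intermediate
17 | (3R,4R)-3-[3,4-bis(benzyloxy)benzyl]-4-(3,4-dimethoxybenzyl)dihydrofuran-2(3H)-one (trans) | COc1ccc(C[C@H]2COC(=O)[C@@H]2Cc2ccc(OCc3ccccc3)c(OCc3ccccc3)c2)cc1OC | intermediate
18 | 3'-O-demethylarctigenin, (3R,4R)-3-(3,4-dihydroxybenzyl)-4-(3,4-dimethoxybenzyl)dihydrofuran-2(3H)-one | COc1ccc(C[C@H]2COC(=O)[C@@H]2Cc2ccc(O)c(O)c2)cc1OC | target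

**Totals**
Total steps: 6. Longest linear sequence: 6 (fully linear; 2, 7 and 15 are bought).

**Three steps most likely to fail, each with a fallback**

Step 1 (benzylation of the unprotected alkynyl Grignard). The risks are O-benzylation, Wurtz coupling of the electron-rich bromide, and alkyne-to-allene isomerisation. The fallback sets out from 1 and comes back at 6, so it also replaces step 2. Compound 1 is silylated (TBSCl, imidazole, DMF) to (R)-tert-butyl(but-3-yn-2-yloxy)dimethylsilane F1. Zirconium-catalysed syn-hydroboration with pinacolborane (cat. Cp2Zr(H)Cl, Et3N, 60 °C) gives (R,E)-tert-butyldimethyl{[4-(4,4,5,5-tetramethyl-1,3,2-dioxaborolan-2-yl)but-3-en-2-yl]oxy}silane F2. Suzuki–Miyaura sp2–sp3 coupling of F2 with 2 (Pd(dppf)Cl2, K3PO4, THF/H2O, 60 °C) gives (R,E)-tert-butyl{[5-(3,4-dimethoxyphenyl)pent-3-en-2-yl]oxy}dimethylsilane F3. TBAF in THF then releases 6. The E geometry now comes from the syn-hydroboration instead of the alkyne reduction.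

Step 4 (ozonolysis next to an electron-rich veratryl ring). The risks are over-oxidation of the arene and loss of the α-chiral aldehyde. The fallback sets out from 10 and comes back at 12. A one-pot Lemieux–Johnson cleavage (cat. OsO4, NaIO4, 2,6-lutidine, dioxane/H2O, rt) dihydroxylates the alkene to ethyl (3R)-3-(3,4-dimethoxybenzyl)-4,5-dihydroxyhexanoate F4. Periodate cleaves F4 in the same flask, before its γ-hydroxyl can lactonise, to aldehyde 12. Crude 12 is reduced at once with NaBH4 and acidified as in step 4 (12 → 13 → 14).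

Step 5 (enolate benzylation). The risks are sluggish or double alkylation and incomplete trans selectivity. The fallback sets out from 14 and comes back at 18. Enolate 16 (LiHMDS, THF, −78 °C) is added to bought 3,4-bis(benzyloxy)benzaldehyde (O=Cc1ccc(OCc2ccccc2)c(OCc2ccccc2)c1). The aldol addition occurs anti to the β-substituent and gives trans-(3S,4R)-3-{[3,4-bis(benzyloxy)phenyl](hydroxy)methyl}-4-(3,4-dimethoxybenzyl)dihydrofuran-2(3H)-one F5. The ring geometry is the same as in 17; the descriptor at C3 changes only because of the new OH, and both carbinol epimers are used. Hydrogenolysis (H2, Pd/C, AcOH, cat. HClO4) then removes the benzylic hydroxyl and both benzyl ethers in one operation to give 18.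

**Further compounds**
F1 | step 1 | (R)-tert-butyl(but-3-yn-2-yloxy)dimethylsilane | C[C@@H](O[Si](C)(C)C(C)(C)C)C#C
F2 | step 1 | (R,E)-tert-butyldimethyl{[4-(4,4,5,5-tetramethyl-1,3,2-dioxaborolan-2-yl)but-3-en-2-yl]oxy}silane | C[C@@H](O[Si](C)(C)C(C)(C)C)/C=C/B1OC(C)(C)C(C)(C)O1
F3 | step 1 | (R,E)-tert-butyl{[5-(3,4-dimethoxyphenyl)pent-3-en-2-yl]oxy}dimethylsilane | C[C@@H](O[Si](C)(C)C(C)(C)C)/C=C/Cc1ccc(OC)c(OC)c1
F4 | step 4 | ethyl (3R)-3-(3,4-dimethoxybenzyl)-4,5-dihydroxyhexanoate (threo diol, two diastereomers) | CCOC(=O)C[C@@H](Cc1ccc(OC)c(OC)c1)C(O)C(C)O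
F5 | step 5 | (3S,4R)-3-{[3,4-bis(benzyloxy)phenyl](hydroxy)methyl}-4-(3,4-dimethoxybenzyl)dihydrofuran-2(3H)-one (trans, carbinol epimers) | COc1ccc(C[C@H]2COC(=O)[C@@H]2C(O)c2ccc(OCc3ccccc3)c(OCc3ccccc3)c2)cc1OC
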